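**Plan**

1. Numbering: tetralin C1 (aryl), C2 and C3 (CH2OH), C4 (CH2), ring A = C4a, C5–C8, C8a. The retrosynthesis cuts C1–C8a by a reverse 1,2-shift to C1–C4a (a spiro[4.5]decadienone), then C1–C4a (phenolate plus quinone methide), then C1–C2 (aldol) and C3–C4 (conjugate addition).
2. Forward: two vanillin units are joined to a C4 butenolide by a tandem dithiane conjugate addition–aldol; desulfurization, LiAlH4 reduction and acetylation give an open-chain benzylic acetate.
3. Fluoride frees both phenols; the C1 quinone methide is attacked by the ring A phenolate at C4a, closing the cyclopentane C1–C2–C3–C4–C4a as a spirodienone.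
4. Acid then moves C1 from C4a to C8a: the cyclopentane grows into the tetralin ring and ring A rearomatizes.
5. Enabling feature: in ring A the C7 oxygen is para to C4a and the C6 methoxy is para to C8a, so the phenolate can bond only through C4a, and the cationic shift is steered to C8a.
6. Stereochemistry: C2 and C3 come from the (5R)-menthyloxy acetal of the butenolide (anti addition, then anti aldol); C1 is set in the ring expansion, trans to the C2 substituent.

Key step: step 10

Remark: the carbinol carbon made in step 5 and the C1 and spiro carbons of 15 are carried as epimer mixtures, because the first is made planar in step 9 and the others are reset or destroyed in step 10.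

**Route**

Step 1
Reactants: 1 vanillin
Product: 2 3-methoxy-4-(triisopropylsilyloxy)benzaldehyde
Conditions: i-Pr3SiCl, imidazole, DMF, rt
Reagents that add atoms: triisopropylsilyl chloride, CC(C)[Si](Cl)(C(C)C)C(C)C
Why: Imidazole-mediated O-silylation of a phenol gives a bulky aryl silyl ether that should survive the organolithium, Raney Ni and LiAlH4 steps and be removable with fluoride.

Step 2
Reactants: 2 3-methoxy-4-(triisopropylsilyloxy)benzaldehyde
Product: 3 2-[3-methoxy-4-(triisopropylsilyloxy)phenyl]-1,3-dithiane
Conditions: HS(CH2)3SH, BF3·OEt2 (cat.), CH2Cl2, 0 °C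
Reagents that add atoms: propane-1,3-dithiol, SCCCS
Why: Lewis-acid-catalysed dithioacetalization of an aryl aldehyde gives the Corey–Seebach acyl anion precursor that later becomes the C4 methylene.

Step 3
Reactants: 4 furfural
Product: 5 5-hydroxy-2(5H)-furanone (racemic)
Conditions: O2, hν (visible), methylene blue (cat.), MeOH, 20 °C
Reagents that add atoms: oxygen, O=O
Why: Singlet-oxygen [4+2] cycloaddition to the furan followed by methanolysis of the endoperoxide, with loss of the formyl carbon as methyl formate, is the standard photooxygenation of furfural to the pseudo-acid.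

Step 4
Reactants: 5 5-hydroxy-2(5H)-furanone (racemic), 6 (−)-menthol
Product: 7 (5R)-5-[(1R,2S,5R)-menthyloxy]-2(5H)-furanone
Conditions: camphorsulfonic acid (cat.), toluene, reflux, Dean–Stark; crystallization from hexane
Reagents that add atoms: none
Why: Acid-catalysed acetalization of the pseudo-acid gives both C5 epimers, which interconvert under the acid, and the (5R)-epimer is expected to crystallize selectively (crystallization-driven epimer enrichment, mother liquor re-equilibrated).

Step 5
Reactants: 3 2-[3-methoxy-4-(triisopropylsilyloxy)phenyl]-1,3-dithiane, 7 (5R)-5-[(1R,2S,5R)-menthyloxy]-2(5H)-furanone, 2 3-methoxy-4-(triisopropylsilyloxy)benzaldehyde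
Product: 10 (3S,4R,5R)-3-{hydroxy[3-methoxy-4-(triisopropylsilyloxy)phenyl]methyl}-4-{2-[3-methoxy-4-(triisopropylsilyloxy)phenyl]-1,3-dithian-2-yl}-5-[(1R,2S,5R)-menthyloxy]dihydrofuran-2(3H)-one (both carbinol epimers), via lithiated dithiane 8 (not isolated), via lactone lithium enolate 9 (not isolated)
Conditions: 3, n-BuLi (1.0 equiv), THF, −78 to −20 °C; then 7, −78 °C; then 2, −78 °C; AcOH quench at −78 °C
Reagents that add atoms: none
Why: Tandem Michael–aldol reaction: the lithiated dithiane adds 1,4 to the butenolide anti to the C5 menthyloxy group and the resulting enolate is trapped by the aldehyde anti to the new C4 substituent, which sets lactone C4 (R) and C3 (S), the future C3 and C2 of the tetralin, while the carbinol centre is left uncontrolled because it is erased later.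

Step 6
Reactants: 10 the dithianyl aldol lactone
Product: 11 (3S,4R,5R)-3-{hydroxy[3-methoxy-4-(triisopropylsilyloxy)phenyl]methyl}-4-[3-methoxy-4-(triisopropylsilyloxy)benzyl]-5-[(1R,2S,5R)-menthyloxy]dihydrofuran-2(3H)-one (both carbinol epimers)
Conditions: Raney Ni (W-2), EtOH, rt
Reagents that add atoms: none
Why: Raney nickel hydrogenolysis of both C–S bonds (Mozingo desulfurization) turns the dithiane carbon into the benzylic CH2 without touching the stereocentres, and a benzylic hydroxyl next to a lactone is known to survive these conditions at room temperature.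

Step 7
Reactants: 11 the benzyl aldol lactone
Product: 12 (2R,3R)-2-{hydroxy[3-methoxy-4-(triisopropylsilyloxy)phenyl]methyl}-3-[3-methoxy-4-(triisopropylsilyloxy)benzyl]butane-1,4-diol (both carbinol epimers)
Conditions: LiAlH4, THF, 0 °C to rt; aqueous NaOH work-up
Reagents that add atoms: none
Why: Hydride reduction of the lactone releases a hemiacetal alkoxide that expels menthoxide, and the resulting aldehyde is reduced at once, so both carbonyl-level carbons become CH2OH and the auxiliary is recovered as menthol.

Step 8
Reactants: 12 the triol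
Product: 13 (2R,3R)-2-{acetoxy[3-methoxy-4-(triisopropylsilyloxy)phenyl]methyl}-3-[3-methoxy-4-(triisopropylsilyloxy)benzyl]butane-1,4-diyl diacetate (both epimers at the benzylic carbon)
Conditions: Ac2O, pyridine, DMAP (cat.), CH2Cl2, 0 °C to rt
Reagents that add atoms: acetic anhydride, CC(=O)OC(C)=O
Why: DMAP-catalysed acylation turns the benzylic oxygen on C1 into a leaving group and masks the two primary alcohols, which would otherwise add to the quinone methide to give a tetrahydrofuran.

Step 9
Reactants: 13 the triacetate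
Product: 15 spirodienone (2R,3R)-[1-(4-hydroxy-3-methoxyphenyl)-7-methoxy-8-oxospiro[4.5]deca-6,9-diene-2,3-diyl]bis(methylene) diacetate (epimers at C1 and at the spiro carbon), via quinone methide phenolate 14 (not isolated)
Conditions: Bu4NF (2.2 equiv), THF (0.005 M), −78 to 0 °C; aqueous NH4Cl
Reagents that add atoms: none
Why: Fluoride cleaves both aryl silyl ethers, the phenolate para to C1 expels acetate by 1,6-elimination to the p-quinone methide, and the ring A phenolate, nucleophilic at carbon only ortho and para to its oxygen, attacks C1 through its para carbon C4a in a 5-exo dearomative 1,6-conjugate addition (the phenolate para-alkylation of the Winstein Ar1-5 type), because C8a is meta to the oxygen and other positions cannot reach, with high dilution suppressing intermolecular capture.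

Step 10
Reactants: 15 the spirodienone
Product: 16 [(1S,2R,3R)-7-hydroxy-1-(4-hydroxy-3-methoxyphenyl)-6-methoxy-1,2,3,4-tetrahydronaphthalene-2,3-diyl]bis(methylene) diacetate
Conditions: CF3CO2H (5 equiv), CH2Cl2, −20 to 0 °C
Reagents that add atoms: none
Why: O-Protonation of the cross-conjugated dienone gives a hydroxycyclohexadienyl cation in which C1, made migration-prone by its electron-rich 4-hydroxy-3-methoxyphenyl group, shifts from the spiro carbon C4a to the neighbouring ring carbon C8a, and loss of the C8a proton rearomatizes ring A to the C7 phenol. The closest known reaction type is the acid-mediated dienone–phenol rearrangement of spiro[4.5]deca-6,9-dien-8-ones to 5,6,7,8-tetrahydro-2-naphthols. The six-membered ring is closed by this enlargement of the cyclopentane through a 1,2-alkyl shift, which in its dissociative limit is a six-membered Friedel–Crafts closure of the tethered p-hydroxybenzyl cation onto C8a, and no other ring is formed. The only new stereocentre, C1, is controlled by the fixed C2 centre: in the half-chair transition state the aryl group takes the pseudo-equatorial position trans to the C2 acetoxymethyl group, and because the C1–C4a bond ionizes readily, both C1 epimers and both spiro epimers of 15 should converge on the 1,2-trans-2,3-trans product. The step needs C1 and not the unactivated C4 methylene to migrate, which the cation-stabilizing aryl group on C1 secures, and it needs C8a and not C5 as the terminus, which the C6 methoxy group secures by making C5 an electron-rich and hindered enol ether carbon while stabilizing, from the para position, the arenium ion formed at C8a.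

Step 11
Reactants: 16 the tetralin diacetate
Product: 17 (+)-isolariciresinol, (1S,2R,3R)-7-hydroxy-1-(4-hydroxy-3-methoxyphenyl)-2,3-bis(hydroxymethyl)-6-methoxy-1,2,3,4-tetrahydronaphthalene
Conditions: K2CO3 (cat.), MeOH, rt, under Ar; neutralization with acidic resin
Reagents that add atoms: none
Why: Base-catalysed transesterification (methanolysis) removes the two primary acetates without affecting any stereocentre.

**Compound list**

1 | vanillin | COc1cc(C=O)ccc1O | starting material
2 | 3-methoxy-4-(triisopropylsilyloxy)benzaldehyde | COc1cc(C=O)ccc1O[Si](C(C)C)(C(C)C)C(C)C | intermediate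
3 | 2-[3-methoxy-4-(triisopropylsilyloxy)phenyl]-1,3-dithiane | COc1cc(C2SCCCS2)ccc1O[Si](C(C)C)(C(C)C)C(C)C | intermediate
4 | furfural | O=Cc1ccco1 | starting material
5 | 5-hydroxy-2(5H)-furanone (racemic) | O=C1C=CC(O)O1 | intermediate
6 | (−)-menthol, (1R,2S,5R)-2-isopropyl-5-methylcyclohexanol | O[C@@H]1C[C@H](C)CC[C@H]1C(C)C | starting material
7 | (5R)-5-[(1R,2S,5R)-menthyloxy]-2(5H)-furanone | O=C1C=C[C@H](O[C@@H]2C[C@H](C)CC[C@H]2C(C)C)O1 | intermediate
8 | 2-lithio-2-[3-methoxy-4-(triisopropylsilyloxy)phenyl]-1,3-dithiane (formed in the flask) | COc1cc(C2([Li])SCCCS2)ccc1O[Si](C(C)C)(C(C)C)C(C)C | intermediate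
9 | lithium enolate of (4R,5R)-4-{2-[3-methoxy-4-(triisopropylsilyloxy)phenyl]-1,3-dithian-2-yl}-5-[(1R,2S,5R)-menthyloxy]dihydrofuran-2(3H)-one (formed in the flask) | [Li]OC1=C[C@@H](C2(SCCCS2)c2ccc(O[Si](C(C)C)(C(C)C)C(C)C)c(OC)c2)[C@H](O[C@@H]2C[C@H](C)CC[C@H]2C(C)C)O1 | intermediate
10 | (3S,4R,5R)-3-{hydroxy[3-methoxy-4-(triisopropylsilyloxy)phenyl]methyl}-4-{2-[3-methoxy-4-(triisopropylsilyloxy)phenyl]-1,3-dithian-2-yl}-5-[(1R,2S,5R)-menthyloxy]dihydrofuran-2(3H)-one, both carbinol epimers | O=C1[C@H](C(O)c2ccc(O[Si](C(C)C)(C(C)C)C(C)C)c(OC)c2)[C@@H](C2(SCCCS2)c2ccc(O[Si](C(C)C)(C(C)C)C(C)C)c(OC)c2)[C@H](O[C@@H]2C[C@H](C)CC[C@H]2C(C)C)O1 | intermediate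
11 | (3S,4R,5R)-3-{hydroxy[3-methoxy-4-(triisopropylsilyloxy)phenyl]methyl}-4-[3-methoxy-4-(triisopropylsilyloxy)benzyl]-5-[(1R,2S,5R)-menthyloxy]dihydrofuran-2(3H)-one, both carbinol epimers | O=C1[C@H](C(O)c2ccc(O[Si](C(C)C)(C(C)C)C(C)C)c(OC)c2)[C@@H](Cc2ccc(O[Si](C(C)C)(C(C)C)C(C)C)c(OC)c2)[C@H](O[C@@H]2C[C@H](C)CC[C@H]2C(C)C)O1 | intermediate
12 | (2R,3R)-2-{hydroxy[3-methoxy-4-(triisopropylsilyloxy)phenyl]methyl}-3-[3-methoxy-4-(triisopropylsilyloxy)benzyl]butane-1,4-diol, both carbinol epimers | COc1cc(C(O)[C@@H](CO)[C@H](CO)Cc2ccc(O[Si](C(C)C)(C(C)C)C(C)C)c(OC)c2)ccc1O[Si](C(C)C)(C(C)C)C(C)C | intermediate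
13 | (2R,3R)-2-{acetoxy[3-methoxy-4-(triisopropylsilyloxy)phenyl]methyl}-3-[3-methoxy-4-(triisopropylsilyloxy)benzyl]butane-1,4-diyl diacetate, both epimers at the benzylic carbon | COc1cc(C(OC(C)=O)[C@@H](COC(C)=O)[C@H](COC(C)=O)Cc2ccc(O[Si](C(C)C)(C(C)C)C(C)C)c(OC)c2)ccc1O[Si](C(C)C)(C(C)C)C(C)C | intermediate
14 | tetrabutylammonium 4-[(2R,3R)-2,3-bis(acetoxymethyl)-4-(3-methoxy-4-oxocyclohexa-2,5-dien-1-ylidene)butyl]-2-methoxyphenolate, the p-quinone methide phenolate (formed in the flask) | COC1=CC(=C[C@@H](COC(C)=O)[C@H](COC(C)=O)Cc2ccc([O-])c(OC)c2)C=CC1=O.CCCC[N+](CCCC)(CCCC)CCCC | intermediate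
15 | (2R,3R)-[1-(4-hydroxy-3-methoxyphenyl)-7-methoxy-8-oxospiro[4.5]deca-6,9-diene-2,3-diyl]bis(methylene) diacetate, epimers at C1 and at the spiro carbon | COc1cc(C2C3(C=CC(=O)C(OC)=C3)C[C@@H](COC(C)=O)[C@@H]2COC(C)=O)ccc1O | intermediate
16 | [(1S,2R,3R)-7-hydroxy-1-(4-hydroxy-3-methoxyphenyl)-6-methoxy-1,2,3,4-tetrahydronaphthalene-2,3-diyl]bis(methylene) diacetate | COc1cc([C@H]2c3cc(O)c(OC)cc3C[C@@H](COC(C)=O)[C@@H]2COC(C)=O)ccc1O | intermediate
17 | (+)-isolariciresinol, (1S,2R,3R)-7-hydroxy-1-(4-hydroxy-3-methoxyphenyl)-2,3-bis(hydroxymethyl)-6-methoxy-1,2,3,4-tetrahydronaphthalene | COc1cc([C@H]2c3cc(O)c(OC)cc3C[C@@H](CO)[C@@H]2CO)ccc1O | target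

**Step count**

Total steps: 11. Longest linear sequence: 9 steps (steps 1, 2, 5, 6, 7, 8, 9, 10, 11; the branch through steps 3 and 4 is equally long).

**Steps most likely to fail**

Step 9. Under naked, basic fluoride the quinone methide may lose the C2 proton and tautomerize to the styrene, or be captured by a phenolate of another molecule before the ipso closure, and the primary acetates may migrate or be cleaved. The fallback sets out from 13 and comes back at 15, and makes the quinone methide by oxidation under non-fluoride conditions. Hydrogenolysis of the benzylic acetate (H2, Pd/C, EtOAc) should give (2R,3R)-2,3-bis[3-methoxy-4-(triisopropylsilyloxy)benzyl]butane-1,4-diyl diacetate F1. Buffered desilylation (Bu4NF, AcOH, THF) should give (−)-secoisolariciresinol 9,9'-diacetate F2, which is C2-symmetric, so dehydrogenation at either benzylic position leads to the same species. DDQ (1.0 equiv, THF, 0 °C), a known dehydrogenation of 4-alkylphenols, should give the neutral quinone methide phenol F3, and addition of Et3N should then close it to 15.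

Step 10. The protonated dienone may fragment and alkylate another molecule instead of rearranging, the C4 methylene may migrate or the shift may go to C5, and facial control at C1 may be incomplete. The fallback sets out from 13 and comes back at 16, and gives up the spiro intermediate. Ionization of the benzylic acetate with BF3·OEt2 in CH2Cl2 at −40 °C and direct Friedel–Crafts closure onto C8a, para to the methoxy group (the established acid cyclization of 7-oxygenated dibenzylbutane lignans), should give the bis(triisopropylsilyl) ether of the tetralin diacetate F4. Bu4NF buffered with AcOH in THF then removes both silyl groups to give 16.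

Step 5. The hindered enolate next to the dithianyl group may be trapped incompletely, and the lithium aldolate may undergo retro-aldol cleavage or proton transfer before the quench. The fallback sets out from enolate 9 and comes back at 11, and makes the C1–C2 bond only after desulfurization. Quenching 9 with aqueous NH4Cl should give (4R,5R)-4-{2-[3-methoxy-4-(triisopropylsilyloxy)phenyl]-1,3-dithian-2-yl}-5-[(1R,2S,5R)-menthyloxy]dihydrofuran-2(3H)-one F5. Raney Ni in EtOH should give (4R,5R)-4-[3-methoxy-4-(triisopropylsilyloxy)benzyl]-5-[(1R,2S,5R)-menthyloxy]dihydrofuran-2(3H)-one F6. Its less hindered lithium enolate (LDA, THF, −78 °C) should then add to aldehyde 2 anti to the benzyl group, the classical aldol of β-benzylbutyrolactones, to give 11.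

**Further compounds**

F1 | step 9 | (2R,3R)-2,3-bis[3-methoxy-4-(triisopropylsilyloxy)benzyl]butane-1,4-diyl diacetate | COc1cc(C[C@@H](COC(C)=O)[C@H](COC(C)=O)Cc2ccc(O[Si](C(C)C)(C(C)C)C(C)C)c(OC)c2)ccc1O[Si](C(C)C)(C(C)C)C(C)C
F2 | step 9 | (−)-secoisolariciresinol 9,9'-diacetate, (2R,3R)-2,3-bis(4-hydroxy-3-methoxybenzyl)butane-1,4-diyl diacetate | COc1cc(C[C@@H](COC(C)=O)[C@H](COC(C)=O)Cc2ccc(O)c(OC)c2)ccc1O
F3 | step 9 | (2R,3R)-2-(4-hydroxy-3-methoxybenzyl)-3-[(3-methoxy-4-oxocyclohexa-2,5-dien-1-ylidene)methyl]butane-1,4-diyl diacetate, the neutral quinone methide phenol | COC1=CC(=C[C@@H](COC(C)=O)[C@H](COC(C)=O)Cc2ccc(O)c(OC)c2)C=CC1=O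
F4 | step 10 | [(1S,2R,3R)-6-methoxy-1-[3-methoxy-4-(triisopropylsilyloxy)phenyl]-7-(triisopropylsilyloxy)-1,2,3,4-tetrahydronaphthalene-2,3-diyl]bis(methylene) diacetate | COc1cc([C@H]2c3cc(O[Si](C(C)C)(C(C)C)C(C)C)c(OC)cc3C[C@@H](COC(C)=O)[C@@H]2COC(C)=O)ccc1O[Si](C(C)C)(C(C)C)C(C)C
F5 | step 5 | (4R,5R)-4-{2-[3-methoxy-4-(triisopropylsilyloxy)phenyl]-1,3-dithian-2-yl}-5-[(1R,2S,5R)-menthyloxy]dihydrofuran-2(3H)-one | O=C1C[C@@H](C2(SCCCS2)c2ccc(O[Si](C(C)C)(C(C)C)C(C)C)c(OC)c2)[C@H](O[C@@H]2C[C@H](C)CC[C@H]2C(C)C)O1
F6 | step 5 | (4R,5R)-4-[3-methoxy-4-(triisopropylsilyloxy)benzyl]-5-[(1R,2S,5R)-menthyloxy]dihydrofuran-2(3H)-one | O=C1C[C@@H](Cc2ccc(O[Si](C(C)C)(C(C)C)C(C)C)c(OC)c2)[C@H](O[C@@H]2C[C@H](C)CC[C@H]2C(C)C)O1
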